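**Plan** (chain numbered C1 = carboxyl carbon to C23 = the CH2 on furan C2)
1. Retrosynthetic cuts, in order: the C1 methyl ester, the sp3–sp3 bond C20–C21, then the sp–sp bond C6–C7 of the diyne. The furan ring is bought intact.
2. Enabling feature: C20 and C21 are two unactivated methylenes inside the (CH2)15 run C9–C23, out of polar reach of the C5–C8 diyne and of the furan ring, yet each is one carbon short of a fatty-acid carboxyl group. Both are therefore made with the same polarity, as primary radicals from two N-acyloxyphthalimides, and joined on nickel; the anodic mixed Kolbe coupling is avoided because it would oxidise the furan.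
3. The radicals are tolerated because the C21 radical is held from furan C2 by C22–C23 (only 4-exo or 5-endo closure is possible) and the C20 radical is eleven methylenes (C9–C19) from alkyne C8.
4. Forward order: methyl hex-5-ynoate → bromoalkyne → Cadiot–Chodkiewicz coupling with pentadec-14-ynoic acid (C6–C7) → NHPI esters of the diyne half-ester and of 4-(furan-2-yl)butanoic acid → doubly decarboxylative coupling (C20–C21) → saponification.
5. Stereochemistry: the target has no stereocentre and no stereogenic double bond, so nothing has to be set.

Key step: step 5

Remark: pentadec-14-ynoic acid and 4-(furan-2-yl)butanoic acid are taken as catalogue building blocks, so the whole carbon skeleton comes from three simple carboxylic acid derivatives.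

**Step 1**
Reactants: 1 methyl hex-5-ynoate
Product: 2 methyl 6-bromohex-5-ynoate
Conditions: NBS, AgNO3 (cat.), acetone, rt, dark
Reagents that add atoms: N-bromosuccinimide, O=C1CCC(=O)N1Br
Why: Silver-catalysed electrophilic bromination of a terminal alkyne (via the silver acetylide) is selective for the alkyne C–H and leaves the methyl ester untouched.

**Step 2**
Reactants: 2 methyl 6-bromohex-5-ynoate; 3 pentadec-14-ynoic acid
Product: 4 21-methoxy-21-oxohenicosa-14,16-diynoic acid
Conditions: CuCl (cat.), NH2OH·HCl (cat.), 30% aq. n-BuNH2, MeOH/THF, 0 °C, slow addition of 2; then cold dilute HCl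
Reagents that add atoms: none
Why: In this Cadiot–Chodkiewicz coupling the copper(I) acetylide of 3 (carboxyl group carried as the ammonium carboxylate) should couple with the 1-bromoalkyne 2 to form the C6–C7 bond, with hydroxylamine holding copper at Cu(I) against Glaser homocoupling and the low temperature sparing the methyl ester from aminolysis.

**Step 3**
Reactants: 4 21-methoxy-21-oxohenicosa-14,16-diynoic acid
Product: 5 21-(1,3-dioxoisoindolin-2-yl) 1-methyl henicosa-5,7-diynedioate
Conditions: N-hydroxyphthalimide, DIC, DMAP (cat.), CH2Cl2, rt
Reagents that add atoms: N-hydroxyphthalimide, O=C1c2ccccc2C(=O)N1O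
Why: Carbodiimide (Steglich-type) esterification should activate the only free carboxyl group of 4 as the redox-active N-acyloxyphthalimide while the methyl ester and the diyne stay inert.

**Step 4**
Reactants: 6 4-(furan-2-yl)butanoic acid
Product: 7 1,3-dioxoisoindolin-2-yl 4-(furan-2-yl)butanoate
Conditions: N-hydroxyphthalimide, DIC, DMAP (cat.), CH2Cl2, rt
Reagents that add atoms: N-hydroxyphthalimide, O=C1c2ccccc2C(=O)N1O
Why: The same carbodiimide (Steglich-type) esterification should give the second redox-active ester under neutral conditions that do not touch the acid-sensitive furan.

**Step 5**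
Reactants: 5 21-(1,3-dioxoisoindolin-2-yl) 1-methyl henicosa-5,7-diynedioate; 7 1,3-dioxoisoindolin-2-yl 4-(furan-2-yl)butanoate
Product: 8 methyl 23-(furan-2-yl)tricosa-5,7-diynoate
Conditions: 7 (3 equiv), NiCl2·6H2O (20 mol%), 2,2′:6′,2″-terpyridine (20 mol%), NaI, DMF, Zn(+)/RVC(−), undivided cell, constant current, rt, dark; then cold dilute HCl
Reagents that add atoms: none
Why: Cathodically regenerated low-valent Ni–terpyridine should pass one electron to each N-acyloxyphthalimide, whose radical anion loses phthalimide anion and CO2 to give the primary radicals at C20 (from 5) and C21 (from 7); one is captured as an alkyl–nickel species that takes up the second radical and forms the C20–C21 bond by reductive elimination from dialkyl-Ni(III). The closest known reaction type is the Ni-electrocatalytic doubly decarboxylative Csp3–Csp3 coupling of two redox-active esters, the reductive counterpart of the mixed Kolbe electrolysis of a fatty acid with a half-ester. No ring is closed and no stereocentre is formed. The step needs cross-coupling over homocoupling, which the threefold excess of the inexpensive partner 7 should secure, and it needs chemoselectivity against the two π-systems, which the structure secures: the C21 radical can reach the furan only by 4-exo (at C2) or 5-endo (at C3) closure, the C20 radical is eleven methylenes from alkyne C8, and the dialkyl diyne and the furan accept an electron only far below the potential at which the NHPI esters do. Running the union reductively and not anodically is what spares the electron-rich 2-alkylfuran, which would be oxidised before a carboxylate in a Kolbe cell.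

**Step 6**
Reactants: 8 methyl 23-(furan-2-yl)tricosa-5,7-diynoate
Product: 9 23-(furan-2-yl)tricosa-5,7-diynoic acid
Conditions: LiOH·H2O, THF/H2O, rt, dark; then cold 1 M HCl to pH 4
Reagents that add atoms: lithium hydroxide, [Li+].[OH-]
Why: Saponification (BAc2) of the unhindered methyl ester at room temperature followed by brief cold acidification should leave the 1,3-diyne and the 2-alkylfuran unchanged, the product being kept from light because diynoic acids photopolymerise in the solid state.

**Compound list**
1 | methyl hex-5-ynoate | COC(=O)CCCC#C | starting material
2 | methyl 6-bromohex-5-ynoate | COC(=O)CCCC#CBr | intermediate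
3 | pentadec-14-ynoic acid | C#CCCCCCCCCCCCCC(=O)O | starting material
4 | 21-methoxy-21-oxohenicosa-14,16-diynoic acid | COC(=O)CCCC#CC#CCCCCCCCCCCCCC(=O)O | intermediate
5 | 21-(1,3-dioxoisoindolin-2-yl) 1-methyl henicosa-5,7-diynedioate | COC(=O)CCCC#CC#CCCCCCCCCCCCCC(=O)ON1C(=O)c2ccccc2C1=O | intermediate
6 | 4-(furan-2-yl)butanoic acid | OC(=O)CCCc1ccco1 | starting material
7 | 1,3-dioxoisoindolin-2-yl 4-(furan-2-yl)butanoate | O=C(CCCc1ccco1)ON1C(=O)c2ccccc2C1=O | intermediate
8 | methyl 23-(furan-2-yl)tricosa-5,7-diynoate | COC(=O)CCCC#CC#CCCCCCCCCCCCCCCCc1ccco1 | intermediate
9 | 23-(furan-2-yl)tricosa-5,7-diynoic acid | O=C(O)CCCC#CC#CCCCCCCCCCCCCCCCc1ccco1 | target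

**Total step count:** 6
**Longest linear sequence:** 5 steps (steps 1, 2, 3, 5, 6)

**Steps most likely to fail**

Step 5. The risks are statistical homocoupling and hydrodecarboxylation of the two radicals, and coordination or carbometalation of the 1,3-diyne by low-valent nickel that diverts the catalyst. The fallback is a polar, two-electron union on palladium that sets out from 2 and comes back at 8. Cadiot–Chodkiewicz coupling of 2 with bought tetradec-13-yn-1-ol F1 (conditions of step 2) should give methyl 20-hydroxyicosa-5,7-diynoate F2. Appel bromination (CBr4, PPh3, CH2Cl2, 0 °C) should then give methyl 20-bromoicosa-5,7-diynoate F3. Separately, bought 2-allylfuran F4 is hydroborated with exactly one equivalent of 9-BBN (THF, rt) to 9-[3-(furan-2-yl)propyl]-9-borabicyclo[3.3.1]nonane F5, which places boron on C21 and leaves no B–H for the diyne. Alkyl–alkyl Suzuki–Miyaura coupling of F3 with F5 (Pd(OAc)2, PCy3, K3PO4·H2O, THF, rt) should form the same C20–C21 bond and give 8.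

Step 2. The risks are oxidative homocoupling of either alkyne partner and aminolysis of the methyl ester by the primary amine. The fallback sets out from 1 and comes back at 4 without a bromoalkyne and without a primary amine. Compound 1 (fivefold excess) and 3 are heterocoupled oxidatively under Eglinton conditions (Cu(OAc)2, pyridine/MeOH, 40 °C). The statistical outcome is accepted because 4 is the only mono-acid formed and should separate by polarity from the neutral and the doubly acidic homocoupling products. No new compound is made on this path.

Step 6. The risks are base-promoted propargyl–allenyl isomerisation next to the diyne and degradation of the furan or the diynoic acid during acidification and concentration. The fallback is a neutral unmasking that sets out from 8 and comes back at 9. Transesterification of 8 with allyl alcohol (Bu2SnO cat., toluene, 90 °C) should give allyl 23-(furan-2-yl)tricosa-5,7-diynoate F6. Pd(PPh3)4 (cat.) with morpholine in THF at rt should then transfer the allyl group to the amine and give 9 after a pH 5 phosphate wash, with no hydroxide and no strong acid.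

**Further compounds**
F1 | step 5 | tetradec-13-yn-1-ol (bought) | C#CCCCCCCCCCCCCO
F2 | step 5 | methyl 20-hydroxyicosa-5,7-diynoate | COC(=O)CCCC#CC#CCCCCCCCCCCCCO
F3 | step 5 | methyl 20-bromoicosa-5,7-diynoate | COC(=O)CCCC#CC#CCCCCCCCCCCCCBr
F4 | step 5 | 2-allylfuran (bought) | C=CCc1ccco1
F5 | step 5 | 9-[3-(furan-2-yl)propyl]-9-borabicyclo[3.3.1]nonane | c1coc(CCCB2C3CCCC2CCC3)c1
F0 | step 2 | none | none
F6 | step 6 | allyl 23-(furan-2-yl)tricosa-5,7-diynoate | C=CCOC(=O)CCCC#CC#CCCCCCCCCCCCCCCCc1ccco1
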